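Assumption: lignan locants are used throughout. C7–C9 and ring B (the central guaiacyl ring) lie on one side of the furofuran, C7'–C9' and ring A (the syringyl ring) on the other, and C7''–C9'' with ring C (the terminal guaiacyl ring) form the glycerol arm. The target is then (7R,8S,7'R,8'S,7''R,8''S).

Assumption: the enantiomer of 1-phenylethylamine that gives the less soluble salt with the (1R,2R)-diacid is fixed in a test crystallisation, and the route is written for it. The configuration of 4 is proved by hydrogenation to trans-cyclohexane-1,2-dicarboxylic acid of known rotation.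

## Structural features

The target is a sesquilignan built on a cis-fused 3,7-dioxabicyclo[3.3.0]octane (furofuran) that carries ring B on C7 and ring A on C7', both on the convex face. Ring B is joined through its 4-oxygen to C8'' of an arylglycerol, with ring C on C7'' and the primary alcohol at C9''. Four contiguous stereocentres (C7, C8, C8', C7') sit in the bicycle. Two more, C7'' and C8'' (anti, erythro), stand side by side in the arm and are insulated from the core by ring B, so each set needs its own source of absolute configuration. The fragile groups are the benzylic ether bonds C7–O and C7'–O (ionised by acid, cut by hydrogenolysis), the benzylic alcohol C7''–OH para to a phenol, and three electron-rich rings that oxidants attack. The core is almost twofold symmetric, so the real difficulty is to place two different aryl groups on a symmetric C8–C8' unit with all four core centres controlled, under a protecting-group plan that needs neither acid nor hydrogen near the benzylic C–O bonds. The key step exploits the fact that C8 and C8' are bonded to each other and each bears one carbon (C9, C9') that is tied to the oxygen on the benzylic carbon of the other half. C8, C8', C9 and C9' are four of the six carbons of a trans-5,6-disubstituted cyclohexa-1,3-diene. Excising the two central sp2 carbons leaves C9 and C9' as aldehydes, each five atoms from O7' and O7.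

## Logic of the disconnections

29 to 28. The O–Si bond on ring A is cut. The last step must not use acid or hydrogen, and a fluoride-labile ether meets that. The gain is small but it fixes the whole protecting-group plan. The forward step needs buffered fluoride so that the p-hydroxybenzyl alcohol of ring C is not ionised.

28 to 25. The C9'' hydroxymethyl group is traced back to a vinyl group (one carbon is added back as =CH2), and the ring C phenol to its acetate. This turns the 1,3-diol into a homoallylic alcohol, the retron of an allylboration. The forward step demands that ozone takes a monosubstituted alkene in the presence of three oxygenated arenes and that the aldehyde is reduced before C8'' can epimerise.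

25 to 22 and 23. The C7''–C8'' bond is cut. Both arm stereocentres then arise in one step, the anti relation from the E geometry of the allylboronate 24 formed in the flask and the absolute sense from a chiral acid. The arm shrinks to a commercial aldehyde and an alkenylboronate. The forward step must rely on catalyst control alone, because the core of 22 is too remote to help.

22 to 21 to 19. The C–B bond is cut (hydroboration of an alkyne), then the O4–CH2 bond of ring B (propargyl ether), then the O–Si bond of ring B. The three carbons that become C8'', C9'' and the lost methylene come from propargyl bromide. The demand is that the ring B silyl ether leaves while the ring A silyl ether stays, which is met by grading them (tert-butyldimethylsilyl against a doubly ortho-flanked triisopropylsilyl).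

19 to 18. The C9–H and C9'–H bonds are replaced by C–OH. A lactol is the natural resting state of an aldehyde that has a γ-hydroxyl, so this uncovers a masked 1,4-dialdehyde. The forward reduction must go through the cyclic oxocarbenium ions without ionising C7–O or C7'–O.

18 to 16 (key). The C9–O and C9'–O bonds are cut and C9 and C9' are reconnected through two sp2 carbons. The bicycle with six stereocentres becomes a monocyclic carbocycle with four, both rings forming in one operation, and C8/C8' are already fixed as the trans centres of the diene. The forward step demands cleavage of the diene without attack on the arenes and without enolisation of the aldehydes.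

16 to 15. The C7–H and C7'–H bonds are cut, giving two ketones. Because the core is nearly twofold symmetric, one reagent can set both carbinols. The demand is high facial control at two α-branched aryl ketones under conditions that do not enolise them.

15 to 10 and 14, then 10 to 5 and 9. The aryl–carbonyl bonds C7'–C1' and C7–C1 are cut. A neutral acyl cross-coupling is chosen because the α-hydrogens are allylic and acidic. The gain is a twofold-symmetric bis-thioester. The demand is a single coupling on one of two homotopic thioesters, met by using 5 in excess and recovering it.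

5 to 4 to 3 to 2 to 1. The thioesters go back to the diacid, the single enantiomer to the racemate, and two hydrogens are removed from C1 and C2 to restore the arene. A commodity acid thereby supplies all six ring carbons, including the two that are later discarded. The forward steps need a trans-selective reduction and a resolution carried out without double-bond migration.

9 to 7 to 6, and 14 to 12 to 11. The C–B bonds are cut back to C–Br and the O–Si bonds to the phenols, which leads to two commercial bromophenols.

## Other disconnections considered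

Alternative 1: The cut is at C7'–C8' and C8–C7, which leaves a four-carbon butenolide A3 between the syringyl dithiane A2 and the ring B aldehyde A4 that already carries the protected arm. In the forward step lithiated A2 adds to the β-carbon of A3 anti to the menthyloxy group, and the lactone enolate is trapped by A4 trans to the new substituent, giving A1.
- In its favour: three components and two C–C bonds in one flask, with C8 and C8' set from a recoverable auxiliary. On precedent, on convergence and on the source of configuration at C8/C8' (auxiliary instead of resolution) it is the better plan.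
- Against it here: no ring is closed, and A1 is still far from the furofuran. The C7 carbinol would be formed with little control. The dithiane must be removed with mercury salts or oxidants next to three electron-rich rings. The ketone so revealed needs a selective reduction, the lactone acetal must be reduced, and the rings must be closed with acid beside the silylene-protected benzylic C7''–O bond.
- Comparison: structurally both plans fix the trans C8/C8' pair early, but the chosen plan sets C7 and C7' in one reagent-controlled step and the alternative at two separate times. Mechanistically the polar Michael–aldol sequence is more secure than the untested cleavage cascade, which is a point for the alternative. In step count the two are expected to be similar, the alternative being more convergent and the chosen plan shorter between key step and core.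

Alternative 2: The cut is at C8–C8' and C7'–O. The precursor A6 is the ether of the C7 oxygen with the syringyl cinnamyl group, with a terminal epoxide at C8–C9. In the forward step Cp2TiCl (trivalent titanium) opens the epoxide to the C8 radical, 5-exo addition to the styrene forms C8–C8' and the first ring, and iodine converts the benzylic C7' centre into an electrophile that the C9 alkoxide captures, giving A5.
- In its favour: one C–C bond, one C–O bond and both rings in one step, and the product is the complete protected target, so only deprotection follows. On step count after the key step and on convergence it is clearly the better plan. The radical conditions are neutral, and the cascade is known for simpler furofurans, so on precedent it is at least the equal of the chosen plan.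
- Against it here: only C7 is defined beforehand, and C8, C8' and C7' are all created in the key step. The ionic closure at C7' is expected to give exo/endo mixtures. A6 is a doubly activated, acid-labile benzylic ether that needs its own enantioselective synthesis. Titanium is used in excess, and A5 ends with hydrogenolysis of benzyl ethers next to C7–O and C7'–O.
- Comparison: structurally the chosen plan has all four core centres in place before the rings form, which is the safer position. Mechanistically a radical–cation cascade stands against a dipolar cleavage with hemiacetal closure. In step economy the alternative wins.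

Alternative 3: The cut is at C3–C4 and C5–C6 of ring B, which is assembled from the pyrone A9 and the ynol ether A8 (the C8'' oxygen becomes the ring B 4-oxygen). In the forward step the electron-rich alkyne adds across C3 and C6 of A9 and the bridged adduct loses CO2 to give the ester A7.
- In its favour: the hindered secondary alkyl aryl ether is formed without substitution at C8''. In this it equals the chosen plan, where C8'' is never substituted either. The regiochemistry follows from the polarisation of both partners. The arm stereocentres would be made and checked on a small molecule before they meet the core, which is better than the late allylboration of the chosen plan.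
- Against it here: it builds an aromatic ring that can be bought in oxidised form and leaves the furofuran unsolved. A7 would still have to be converted into an aldehyde such as A4 and joined to the core by another strategy. A8 must be made from a hindered alcohol with strong base, and the cycloaddition needs heat.
- Comparison: structurally it addresses only the junction of arm and ring B. Mechanistically it is a reliable pericyclic sequence. In step economy it adds steps, and it is best seen as a possible front end to Alternative 1 or 2 and not as a competitor for the core.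

Key step: step 12

## Steps

Step 1
Reactants: 1 phthalic acid
Product: 2 (±)-trans-cyclohexa-3,5-diene-1,2-dicarboxylic acid (trans-1,2-dihydrophthalic acid)
Conditions: e−, Pb cathode, divided cell, 5 % aq. H2SO4–1,4-dioxane, 15 °C
Reagents that add atoms: none
Why: Cathodic two-electron, two-proton (Birch-type) reduction of an arene activated by two carboxyl groups; kinetic protonation should give the trans-1,2-dihydro acid, the same product that sodium amalgam gives, without mercury.

Step 2
Reactants: 2 (±)-trans-cyclohexa-3,5-diene-1,2-dicarboxylic acid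
Product: 3 1-phenylethylammonium (1R,2R)-2-carboxycyclohexa-3,5-diene-1-carboxylate (1:1 salt, crystalline)
Conditions: 1-phenylethylamine (1 equiv, enantiomer chosen to crystallise the (1R,2R)-diacid), EtOH, below 40 °C then 4 °C; recrystallise
Reagents that add atoms: 1-phenylethylamine, CC(N)c1ccccc1
Why: Classical resolution through diastereomeric salts; no stereocentre is made, one enantiomer of 2 is selected, and the temperature is kept low so that the diene does not migrate into conjugation.

Step 3
Reactants: 3 1-phenylethylammonium (1R,2R)-2-carboxycyclohexa-3,5-diene-1-carboxylate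
Product: 4 (1R,2R)-cyclohexa-3,5-diene-1,2-dicarboxylic acid
Conditions: 1 M HCl, EtOAc, 0 °C
Reagents that add atoms: none
Why: Simple liberation of the acid from its salt by a stronger acid in the cold; C1 and C2, the later C8 and C8', are not touched.

Step 4
Reactants: 4 (1R,2R)-cyclohexa-3,5-diene-1,2-dicarboxylic acid
Product: 5 S,S'-diphenyl (1R,2R)-cyclohexa-3,5-diene-1,2-bis(carbothioate)
Conditions: PhSH, DCC, 1-hydroxybenzotriazole, EtOAc, 0 → 20 °C
Reagents that add atoms: thiophenol, Sc1ccccc1
Why: Carbodiimide thioesterification (Steglich type) run without amine base, so that the allylic α-hydrogens are not removed and the trans relation is kept.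

Step 5
Reactants: 6 4-bromo-2-methoxyphenol
Product: 7 (4-bromo-2-methoxyphenoxy)(tert-butyl)dimethylsilane
Conditions: TBSCl, imidazole, DMF, 20 °C
Reagents that add atoms: tert-butyldimethylsilyl chloride, CC(C)(C)[Si](C)(C)Cl
Why: Standard silylation of a phenol; the tert-butyldimethylsilyl group is chosen for ring B because it must later leave before the ring A silyl ether.

Step 6
Reactants: 7 (4-bromo-2-methoxyphenoxy)(tert-butyl)dimethylsilane
Product: 9 [4-(tert-butyldimethylsilyloxy)-3-methoxyphenyl]boronic acid, via aryllithium 8 (not isolated)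
Conditions: n-BuLi, THF, −78 °C; B(OiPr)3, −78 → 0 °C; aq. NH4Cl, pH 5
Reagents that add atoms: triisopropyl borate, CC(C)OB(OC(C)C)OC(C)C; water, O
Why: Bromine–lithium exchange at −78 °C is faster than any attack on the silyl ether, and the borate trap followed by mild hydrolysis gives the boronic acid.

Step 7
Reactants: 5 S,S'-diphenyl (1R,2R)-cyclohexa-3,5-diene-1,2-bis(carbothioate); 9 [4-(tert-butyldimethylsilyloxy)-3-methoxyphenyl]boronic acid
Product: 10 S-phenyl (1R,6R)-6-[4-(tert-butyldimethylsilyloxy)-3-methoxybenzoyl]cyclohexa-2,4-diene-1-carbothioate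
Conditions: 5 (2.5 equiv, excess recovered), Pd2(dba)3 (2.5 mol %), P(OEt)3 (20 mol %), Cu(O2CC4H3S) (copper thiophene-2-carboxylate, 1.5 equiv), THF, 20 °C
Reagents that add atoms: none
Why: Liebeskind–Srogl coupling: zerovalent palladium inserts into the C(O)–S bond, the copper carboxylate takes up the thiolate and activates boron, and no base is present that could remove the α-hydrogen. The two thioesters of 5 are homotopic, so one coupling gives a single compound, and the excess of 5 should suppress the second coupling.

Step 8
Reactants: 11 4-bromo-2,6-dimethoxyphenol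
Product: 12 (4-bromo-2,6-dimethoxyphenoxy)triisopropylsilane
Conditions: TIPSOTf, 2,6-lutidine, CH2Cl2, 0 → 20 °C
Reagents that add atoms: triisopropylsilyl trifluoromethanesulfonate, CC(C)[Si](C(C)C)(C(C)C)OS(=O)(=O)C(F)(F)F
Why: Silylation of a hindered phenol needs the triflate; the triisopropylsilyl ether between two methoxy groups is meant to last to the final step.

Step 9
Reactants: 12 (4-bromo-2,6-dimethoxyphenoxy)triisopropylsilane
Product: 14 [3,5-dimethoxy-4-(triisopropylsilyloxy)phenyl]boronic acid, via aryllithium 13 (not isolated)
Conditions: n-BuLi, THF, −78 °C; B(OiPr)3, −78 → 0 °C; aq. NH4Cl, pH 5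
Reagents that add atoms: triisopropyl borate, CC(C)OB(OC(C)C)OC(C)C; water, O
Why: Same lithiation–borylation as in step 6; the lithium sits para to the silyloxy group, so no silyl migration is possible.

Step 10
Reactants: 10 S-phenyl (1R,6R)-6-[4-(tert-butyldimethylsilyloxy)-3-methoxybenzoyl]cyclohexa-2,4-diene-1-carbothioate; 14 [3,5-dimethoxy-4-(triisopropylsilyloxy)phenyl]boronic acid
Product: 15 [(1R,6R)-6-[3,5-dimethoxy-4-(triisopropylsilyloxy)benzoyl]cyclohexa-2,4-dien-1-yl][4-(tert-butyldimethylsilyloxy)-3-methoxyphenyl]methanone
Conditions: 14 (1.3 equiv), Pd2(dba)3 (2.5 mol %), P(OEt)3 (20 mol %), Cu(O2CC4H3S) (1.5 equiv), THF, 20 °C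
Reagents that add atoms: none
Why: Second Liebeskind–Srogl coupling on the remaining thioester; the ketone already present is inert under these neutral conditions, and the product is used at once because its α-hydrogens are both allylic and α to carbonyl.

Step 11
Reactants: 15 [(1R,6R)-6-[3,5-dimethoxy-4-(triisopropylsilyloxy)benzoyl]cyclohexa-2,4-dien-1-yl][4-(tert-butyldimethylsilyloxy)-3-methoxyphenyl]methanone
Product: 16 (R)-[(1R,6R)-6-[(R)-[3,5-dimethoxy-4-(triisopropylsilyloxy)phenyl](hydroxy)methyl]cyclohexa-2,4-dien-1-yl][4-(tert-butyldimethylsilyloxy)-3-methoxyphenyl]methanol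
Conditions: (S)-Me-CBS oxazaborolidine [(S)-1-methyl-3,3-diphenyltetrahydro-1H,3H-pyrrolo[1,2-c][1,3,2]oxazaborole, 0.5 equiv], catecholborane (3 equiv), toluene–CH2Cl2, −78 °C; MeOH; pH 7 buffer
Reagents that add atoms: none
Why: Corey–Bakshi–Shibata reduction; with the aryl group as the large substituent the (S)-catalyst should deliver hydride to give the (R)-carbinol at C7 and at C7', and Felkin–Anh addition anti to the ring carbon that bears the other arm points the same way, so catalyst and substrate are expected to reinforce each other. Catecholborane does not hydroborate the diene at −78 °C, and the Lewis-acidic medium should not enolise the ketones.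

Step 12
Reactants: 16 (R)-[(1R,6R)-6-[(R)-[3,5-dimethoxy-4-(triisopropylsilyloxy)phenyl](hydroxy)methyl]cyclohexa-2,4-dien-1-yl][4-(tert-butyldimethylsilyloxy)-3-methoxyphenyl]methanol
Product: 18 (1R,3S,3aR,4R,6S,6aR)-1-[4-(tert-butyldimethylsilyloxy)-3-methoxyphenyl]-4-[3,5-dimethoxy-4-(triisopropylsilyloxy)phenyl]tetrahydro-1H,3H-furo[3,4-c]furan-3,6-diol (bis-lactol; anomers interconvert), via diol dialdehyde 17 (not isolated)
Conditions: O3/O2, CH2Cl2–MeOH (5:1), NaHCO3 (solid), Sudan Red 7B, −78 °C; Me2S, −78 → 20 °C
Reagents that add atoms: ozone, [O-][O+]=O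
Why: Proposed new method: ozone adds as a 1,3-dipole to each C=C of the diene (primary ozonide, cycloreversion to carbonyl and carbonyl oxide, capture of the carbonyl oxide by methanol or by the neighbouring hydroxyl, reduction of the hydroperoxide by Me2S), so that C9 and C9' become aldehydes and the two central carbons leave as glyoxal. The closest known reaction types are the ozonolysis of cyclohexa-1,3-dienes to 1,4-dicarbonyl compounds and the spontaneous lactol formation of γ-hydroxy aldehydes; their union as a furofuran synthesis is untested. One ring closes by 5-exo-trig addition of the C7 hydroxyl to the C9' aldehyde (bond C9'–O) and the other by 5-exo-trig addition of the C7' hydroxyl to the C9 aldehyde (bond C9–O); closure onto the aldehyde of the same arm would be four-membered and should not compete. The cis fusion follows from the trans arrangement at C8/C8' fixed in 4, because only then can each arm reach the aldehyde on the other carbon after rotation about C8–C8'; these two centres and C7/C7' from step 11 are not touched. The new centres C9 and C9' are anomeric, settle under thermodynamic control (hydroxyl on the convex face expected) and vanish in step 13, so their ratio does not matter. The step needs chemoselectivity for the diene over two oxygenated arenes, which should be secured by the much higher rate of ozone with a conjugated diene at −78 °C, by dosing to the bleaching of the dye, and by a precursor in which both phenols are silyl ethers and no benzyl ether is exposed. It also needs retention at C8/C8': solid NaHCO3 only scavenges acid, and each aldehyde is captured intramolecularly as soon as it is unveiled.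

Step 13
Reactants: 18 (1R,3S,3aR,4R,6S,6aR)-1-[4-(tert-butyldimethylsilyloxy)-3-methoxyphenyl]-4-[3,5-dimethoxy-4-(triisopropylsilyloxy)phenyl]tetrahydro-1H,3H-furo[3,4-c]furan-3,6-diol
Product: 19 (1R,3aS,4R,6aS)-1-[4-(tert-butyldimethylsilyloxy)-3-methoxyphenyl]-4-[3,5-dimethoxy-4-(triisopropylsilyloxy)phenyl]tetrahydro-1H,3H-furo[3,4-c]furan
Conditions: Et3SiH, BF3·OEt2 (promoter), CH2Cl2, −78 °C; Et3N quench
Reagents that add atoms: none
Why: Ionic hydrogenation of both lactols through cyclic oxocarbenium ions, a standard end of furofuran syntheses; at −78 °C the benzylic C7–O and C7'–O bonds, which carry only silyloxy-substituted rings, should not ionise, so the four core centres are kept.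

Step 14
Reactants: 19 (1R,3aS,4R,6aS)-1-[4-(tert-butyldimethylsilyloxy)-3-methoxyphenyl]-4-[3,5-dimethoxy-4-(triisopropylsilyloxy)phenyl]tetrahydro-1H,3H-furo[3,4-c]furan
Product: 21 (1R,3aS,4R,6aS)-4-[3,5-dimethoxy-4-(triisopropylsilyloxy)phenyl]-1-[3-methoxy-4-(prop-2-yn-1-yloxy)phenyl]tetrahydro-1H,3H-furo[3,4-c]furan, via caesium phenolate 20 (not isolated)
Conditions: Cs2CO3, DMF–H2O (10:1), 20 °C; then HC≡CCH2Br, 20 °C
Reagents that add atoms: propargyl bromide, C#CCBr
Why: Carbonate-mediated cleavage of the aryl tert-butyldimethylsilyl ether followed in the same flask by Williamson alkylation; the triisopropylsilyl ether, bulkier and flanked by two methoxy groups, is expected to survive.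

Step 15
Reactants: 21 (1R,3aS,4R,6aS)-4-[3,5-dimethoxy-4-(triisopropylsilyloxy)phenyl]-1-[3-methoxy-4-(prop-2-yn-1-yloxy)phenyl]tetrahydro-1H,3H-furo[3,4-c]furan
Product: 22 2-[(E)-3-{4-[(1R,3aS,4R,6aS)-4-[3,5-dimethoxy-4-(triisopropylsilyloxy)phenyl]tetrahydro-1H,3H-furo[3,4-c]furan-1-yl]-2-methoxyphenoxy}prop-1-en-1-yl]-4,4,5,5-tetramethyl-1,3,2-dioxaborolane
Conditions: pinacolborane, Cp2Zr(H)Cl (10 mol %), Et3N (10 mol %), CH2Cl2, 40 °C
Reagents that add atoms: pinacolborane, [H]B1OC(C)(C)C(C)(C)O1
Why: Zirconium-catalysed hydroboration of a terminal alkyne; syn, anti-Markovnikov addition should give the (E)-alkenylboronate only.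

Step 16
Reactants: 22 the (E)-alkenyl pinacol boronate of step 15; 23 4-formyl-2-methoxyphenyl acetate (vanillin acetate)
Product: 25 4-[(1R,2S)-1-hydroxy-2-{4-[(1R,3aS,4R,6aS)-4-[3,5-dimethoxy-4-(triisopropylsilyloxy)phenyl]tetrahydro-1H,3H-furo[3,4-c]furan-1-yl]-2-methoxyphenoxy}but-3-en-1-yl]-2-methoxyphenyl acetate, via allylboronate 24 (not isolated)
Conditions: [Ir(cod)2]BF4 (5 mol %), PCy3 (10 mol %), H2-activated; (S)-TRIP [(S)-3,3'-bis(2,4,6-triisopropylphenyl)-1,1'-binaphthyl-2,2'-diyl hydrogen phosphate, 10 mol %], 23 (1.5 equiv), 4 Å sieves, ClCH2CH2Cl, 20 °C; aq. work-up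
Reagents that add atoms: none
Why: An iridium hydride shifts the double bond of 22 into conjugation with oxygen to give the (E)-γ-aryloxyallylboronate 24, which adds to the aldehyde through a chair (Zimmerman–Traxler) transition state, so that the E geometry sets the anti (7'',8'') relation. The phosphoric acid, the mirror image of the one that gives (R)-carbinols from benzaldehyde and allyl pinacolboronate, should direct attack to the Si face and so give 7''R and with it 8''S; the remote core exerts no bias.

Step 17
Reactants: 25 4-[(1R,2S)-1-hydroxy-2-(aryloxy)but-3-en-1-yl]-2-methoxyphenyl acetate of step 16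
Product: 28 (1R,2S)-2-{4-[(1R,3aS,4R,6aS)-4-[3,5-dimethoxy-4-(triisopropylsilyloxy)phenyl]tetrahydro-1H,3H-furo[3,4-c]furan-1-yl]-2-methoxyphenoxy}-1-(4-hydroxy-3-methoxyphenyl)propane-1,3-diol, via aldehyde 26 (not isolated), via diol acetate 27 (not isolated)
Conditions: O3/O2, CH2Cl2–MeOH (1:1), Sudan Red 7B, −78 °C; NaBH4, −78 → 0 °C; K2CO3, 20 °C
Reagents that add atoms: ozone, [O-][O+]=O
Why: Ozonolysis of the vinyl group with borohydride work-up gives the C9'' alcohol; the α-aryloxy aldehyde is reduced in the cold before C8'' can epimerise. Methanolysis then removes the aryl acetate, which until then has kept ring C electron-poor towards ozone.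

Step 18
Reactants: 28 (1R,2S)-2-(aryloxy)-1-(4-hydroxy-3-methoxyphenyl)propane-1,3-diol of step 17
Product: 29 target, (7R,8S,7'R,8'S,7''R,8''S)
Conditions: Bu4NF, AcOH, THF, 0 → 20 °C
Reagents that add atoms: none
Why: Fluoride cleavage of the last aryl silyl ether, buffered with acetic acid so that the p-hydroxybenzyl alcohol and the benzylic ethers are not exposed to strong base; no acid and no hydrogen are used at the end.

## Compound list

1 | phthalic acid | OC(=O)c1ccccc1C(=O)O | starting material
2 | (±)-trans-cyclohexa-3,5-diene-1,2-dicarboxylic acid (both enantiomers shown) | OC(=O)[C@@H]1C=CC=C[C@H]1C(=O)O.OC(=O)[C@H]1C=CC=C[C@@H]1C(=O)O | intermediate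
3 | 1-phenylethylammonium (1R,2R)-2-carboxycyclohexa-3,5-diene-1-carboxylate (one amine enantiomer, its stereocentre left unspecified in the SMILES here and in step 2) | OC(=O)[C@@H]1C=CC=C[C@H]1C([O-])=O.CC([NH3+])c1ccccc1 | intermediate
4 | (1R,2R)-cyclohexa-3,5-diene-1,2-dicarboxylic acid | OC(=O)[C@@H]1C=CC=C[C@H]1C(=O)O | intermediate
5 | S,S'-diphenyl (1R,2R)-cyclohexa-3,5-diene-1,2-bis(carbothioate) | O=C(Sc1ccccc1)[C@@H]1C=CC=C[C@H]1C(=O)Sc1ccccc1 | intermediate
6 | 4-bromo-2-methoxyphenol | COc1cc(Br)ccc1O | starting material
7 | (4-bromo-2-methoxyphenoxy)(tert-butyl)dimethylsilane | COc1cc(Br)ccc1O[Si](C)(C)C(C)(C)C | intermediate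
8 | [4-(tert-butyldimethylsilyloxy)-3-methoxyphenyl]lithium | COc1cc([Li])ccc1O[Si](C)(C)C(C)(C)C | intermediate (not isolated)
9 | [4-(tert-butyldimethylsilyloxy)-3-methoxyphenyl]boronic acid | COc1cc(B(O)O)ccc1O[Si](C)(C)C(C)(C)C | intermediate
10 | S-phenyl (1R,6R)-6-[4-(tert-butyldimethylsilyloxy)-3-methoxybenzoyl]cyclohexa-2,4-diene-1-carbothioate | COc1cc(C(=O)[C@@H]2C=CC=C[C@H]2C(=O)Sc2ccccc2)ccc1O[Si](C)(C)C(C)(C)C | intermediate
11 | 4-bromo-2,6-dimethoxyphenol | COc1cc(Br)cc(OC)c1O | starting material
12 | (4-bromo-2,6-dimethoxyphenoxy)triisopropylsilane | COc1cc(Br)cc(OC)c1O[Si](C(C)C)(C(C)C)C(C)C | intermediate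
13 | [3,5-dimethoxy-4-(triisopropylsilyloxy)phenyl]lithium | COc1cc([Li])cc(OC)c1O[Si](C(C)C)(C(C)C)C(C)C | intermediate (not isolated)
14 | [3,5-dimethoxy-4-(triisopropylsilyloxy)phenyl]boronic acid | COc1cc(B(O)O)cc(OC)c1O[Si](C(C)C)(C(C)C)C(C)C | intermediate
15 | [(1R,6R)-6-[3,5-dimethoxy-4-(triisopropylsilyloxy)benzoyl]cyclohexa-2,4-dien-1-yl][4-(tert-butyldimethylsilyloxy)-3-methoxyphenyl]methanone | COc1cc(C(=O)[C@@H]2C=CC=C[C@H]2C(=O)c2cc(OC)c(O[Si](C(C)C)(C(C)C)C(C)C)c(OC)c2)ccc1O[Si](C)(C)C(C)(C)C | intermediate
16 | (R)-[(1R,6R)-6-[(R)-[3,5-dimethoxy-4-(triisopropylsilyloxy)phenyl](hydroxy)methyl]cyclohexa-2,4-dien-1-yl][4-(tert-butyldimethylsilyloxy)-3-methoxyphenyl]methanol | COc1cc([C@H](O)[C@@H]2C=CC=C[C@H]2[C@@H](O)c2cc(OC)c(O[Si](C(C)C)(C(C)C)C(C)C)c(OC)c2)ccc1O[Si](C)(C)C(C)(C)C | intermediate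
17 | (2R,3R)-2-[(R)-[4-(tert-butyldimethylsilyloxy)-3-methoxyphenyl](hydroxy)methyl]-3-[(R)-[3,5-dimethoxy-4-(triisopropylsilyloxy)phenyl](hydroxy)methyl]butanedial | COc1cc([C@H](O)[C@H](C=O)[C@@H](C=O)[C@@H](O)c2cc(OC)c(O[Si](C(C)C)(C(C)C)C(C)C)c(OC)c2)ccc1O[Si](C)(C)C(C)(C)C | intermediate (not isolated)
18 | (1R,3S,3aR,4R,6S,6aR)-1-[4-(tert-butyldimethylsilyloxy)-3-methoxyphenyl]-4-[3,5-dimethoxy-4-(triisopropylsilyloxy)phenyl]tetrahydro-1H,3H-furo[3,4-c]furan-3,6-diol | COc1cc([C@@H]2O[C@H](O)[C@@H]3[C@H]2[C@@H](O)O[C@H]3c2cc(OC)c(O[Si](C(C)C)(C(C)C)C(C)C)c(OC)c2)ccc1O[Si](C)(C)C(C)(C)C | intermediate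
19 | (1R,3aS,4R,6aS)-1-[4-(tert-butyldimethylsilyloxy)-3-methoxyphenyl]-4-[3,5-dimethoxy-4-(triisopropylsilyloxy)phenyl]tetrahydro-1H,3H-furo[3,4-c]furan | COc1cc([C@@H]2OC[C@@H]3[C@H]2CO[C@H]3c2cc(OC)c(O[Si](C(C)C)(C(C)C)C(C)C)c(OC)c2)ccc1O[Si](C)(C)C(C)(C)C | intermediate
20 | caesium 4-[(1R,3aS,4R,6aS)-4-[3,5-dimethoxy-4-(triisopropylsilyloxy)phenyl]tetrahydro-1H,3H-furo[3,4-c]furan-1-yl]-2-methoxyphenolate | COc1cc([C@@H]2OC[C@@H]3[C@H]2CO[C@H]3c2cc(OC)c(O[Si](C(C)C)(C(C)C)C(C)C)c(OC)c2)ccc1[O-].[Cs+] | intermediate (not isolated)
21 | (1R,3aS,4R,6aS)-4-[3,5-dimethoxy-4-(triisopropylsilyloxy)phenyl]-1-[3-methoxy-4-(prop-2-yn-1-yloxy)phenyl]tetrahydro-1H,3H-furo[3,4-c]furan | COc1cc([C@@H]2OC[C@@H]3[C@H]2CO[C@H]3c2cc(OC)c(O[Si](C(C)C)(C(C)C)C(C)C)c(OC)c2)ccc1OCC#C | intermediate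
22 | 2-[(E)-3-{4-[(1R,3aS,4R,6aS)-4-[3,5-dimethoxy-4-(triisopropylsilyloxy)phenyl]tetrahydro-1H,3H-furo[3,4-c]furan-1-yl]-2-methoxyphenoxy}prop-1-en-1-yl]-4,4,5,5-tetramethyl-1,3,2-dioxaborolane | COc1cc([C@@H]2OC[C@@H]3[C@H]2CO[C@H]3c2cc(OC)c(O[Si](C(C)C)(C(C)C)C(C)C)c(OC)c2)ccc1OC/C=C/B1OC(C)(C)C(C)(C)O1 | intermediate
23 | 4-formyl-2-methoxyphenyl acetate | COc1cc(C=O)ccc1OC(C)=O | starting material
24 | 2-[(E)-3-{4-[(1R,3aS,4R,6aS)-4-[3,5-dimethoxy-4-(triisopropylsilyloxy)phenyl]tetrahydro-1H,3H-furo[3,4-c]furan-1-yl]-2-methoxyphenoxy}prop-2-en-1-yl]-4,4,5,5-tetramethyl-1,3,2-dioxaborolane | COc1cc([C@@H]2OC[C@@H]3[C@H]2CO[C@H]3c2cc(OC)c(O[Si](C(C)C)(C(C)C)C(C)C)c(OC)c2)ccc1O/C=C/CB1OC(C)(C)C(C)(C)O1 | intermediate (not isolated)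
25 | 4-[(1R,2S)-1-hydroxy-2-{4-[(1R,3aS,4R,6aS)-4-[3,5-dimethoxy-4-(triisopropylsilyloxy)phenyl]tetrahydro-1H,3H-furo[3,4-c]furan-1-yl]-2-methoxyphenoxy}but-3-en-1-yl]-2-methoxyphenyl acetate | COc1cc([C@@H](O)[C@H](C=C)Oc2ccc([C@@H]3OC[C@@H]4[C@H]3CO[C@H]4c3cc(OC)c(O[Si](C(C)C)(C(C)C)C(C)C)c(OC)c3)cc2OC)ccc1OC(C)=O | intermediate
26 | 4-[(1R,2R)-1-hydroxy-3-oxo-2-{4-[(1R,3aS,4R,6aS)-4-[3,5-dimethoxy-4-(triisopropylsilyloxy)phenyl]tetrahydro-1H,3H-furo[3,4-c]furan-1-yl]-2-methoxyphenoxy}propyl]-2-methoxyphenyl acetate | COc1cc([C@@H](O)[C@H](C=O)Oc2ccc([C@@H]3OC[C@@H]4[C@H]3CO[C@H]4c3cc(OC)c(O[Si](C(C)C)(C(C)C)C(C)C)c(OC)c3)cc2OC)ccc1OC(C)=O | intermediate (not isolated)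
27 | 4-[(1R,2S)-1,3-dihydroxy-2-{4-[(1R,3aS,4R,6aS)-4-[3,5-dimethoxy-4-(triisopropylsilyloxy)phenyl]tetrahydro-1H,3H-furo[3,4-c]furan-1-yl]-2-methoxyphenoxy}propyl]-2-methoxyphenyl acetate | COc1cc([C@@H](O)[C@H](CO)Oc2ccc([C@@H]3OC[C@@H]4[C@H]3CO[C@H]4c3cc(OC)c(O[Si](C(C)C)(C(C)C)C(C)C)c(OC)c3)cc2OC)ccc1OC(C)=O | intermediate (not isolated)
28 | (1R,2S)-2-{4-[(1R,3aS,4R,6aS)-4-[3,5-dimethoxy-4-(triisopropylsilyloxy)phenyl]tetrahydro-1H,3H-furo[3,4-c]furan-1-yl]-2-methoxyphenoxy}-1-(4-hydroxy-3-methoxyphenyl)propane-1,3-diol | COc1cc([C@@H](O)[C@H](CO)Oc2ccc([C@@H]3OC[C@@H]4[C@H]3CO[C@H]4c3cc(OC)c(O[Si](C(C)C)(C(C)C)C(C)C)c(OC)c3)cc2OC)ccc1O | intermediate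
29 | (1R,2S)-2-{4-[(1R,3aS,4R,6aS)-4-(4-hydroxy-3,5-dimethoxyphenyl)tetrahydro-1H,3H-furo[3,4-c]furan-1-yl]-2-methoxyphenoxy}-1-(4-hydroxy-3-methoxyphenyl)propane-1,3-diol | COc1cc([C@@H](O)[C@H](CO)Oc2ccc([C@@H]3OC[C@@H]4[C@H]3CO[C@H]4c3cc(OC)c(O)c(OC)c3)cc2OC)ccc1O | target

## Step count and least certain steps

Total: 18 steps. Longest linear sequence: 14 steps (steps 1–4, 7, 10–18, from phthalic acid).

Step 12 (key step). The most likely failure is oxidation of the oxygenated arenes in competition with the second cleavage. Once the first C=C is cut, the remaining one is conjugated with or flanked by carbonyl-level carbon and reacts more slowly, so the margin over the syringyl ring narrows. A second risk is enolisation of the aldehydes before they close, which would scramble C8/C8'.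
Fallback (known chemistry): setting out from 16, both double bonds are dihydroxylated (OsO4 cat., N-methylmorpholine N-oxide, acetone–water), which arenes tolerate, to give the cyclohexane-1,2,3,4-tetrol F1. Glycol cleavage with NaIO4 in buffered aqueous THF then cuts the three C–C bonds between the four carbinol carbons. The two central carbons leave as formic acid, dialdehyde 17 forms and closes as before, and the route is rejoined at 18.

Step 7 (and likewise step 10). The acyl group sits on a ring carbon that is allylic to the diene. The acylpalladium intermediate may lose CO to a cyclohexadienyl–palladium species, and β-hydride loss would then aromatise the ring. Slow coupling also gives time for the double bonds to drift into conjugation with the carbonyl.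
Fallback: setting out from 4, the acid is converted with 2,2'-dipyridyl disulfide and PPh3 into the bis(S-pyridin-2-yl) thioester F2. At −78 °C this reacts in turn with one equivalent of the arylmagnesium bromide F3 (from 7 and Mg) to give the keto thioester F4, and then with the arylmagnesium bromide F5 (from 12 and Mg). The chelated pyridyl thioester acylates faster than the Grignard reagent deprotonates, and no palladium is involved. The route is rejoined at 15.

Step 11. Facial control may be insufficient at one or both carbonyls, because the catalyst has to tell an aryl group from an α-branched ring carbon and the intrinsic preference of the substrate is only inferred. The outcome would be a mixture of carbinol epimers.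
Fallback: setting out from 15, the reduction is run under substrate control alone (NaBH4, CeCl3·7H2O, MeOH–THF, −78 °C, a Luche reduction) to give the mixture of carbinol epimers F6. Chromatography delivers 16, and the other diastereomers are oxidised back to 15 with Dess–Martin periodinane (NaHCO3, CH2Cl2) and recycled. The route is rejoined at 16.

Step 2. The two diastereomeric salts may not differ enough in solubility, and prolonged warming during recrystallisation may move the double bonds.
Fallback: setting out from 2, the racemate is thioesterified as in step 4 to give the racemic bis(S-phenyl) thioester F7. This neutral, UV-active compound is resolved by preparative chromatography on a chiral stationary phase (supercritical CO2–MeOH). The route is rejoined at 5.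

Step 16. An uncatalysed background allylboration or hydrolysis of the enol-ether allylboronate by traces of water may erode the facial control or divert the reagent. Any loss of control gives diastereomers that differ only far from the core and are hard to separate.
Fallback: setting out from 19, phenolate 20 is made as in step 14 and alkylated with ethyl bromoacetate to give the aryloxyacetate F8. Vanillin F9 is silylated (TIPSCl, imidazole) to the aldehyde F10. The lithium enolate of F8 (LDA, THF, −78 °C) adds to F10 to give the erythro-rich β-hydroxy ester F11. LiBH4 reduction and preparative HPLC of the two erythro diastereomers give the (7''R,8''S)-diol F12, and Bu4NF–AcOH removes both silyl ethers. This path has no absolute control in the arm and gives up half of the material, but it uses only established steps. The route is rejoined at 29.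

Step 14. The triisopropylsilyl ether on ring A may be lost alongside the tert-butyldimethylsilyl ether, and both phenols would then be alkylated.
Fallback: setting out from 19, both silyl ethers are removed with Bu4NF to give the diphenol F13. One equivalent of propargyl bromide (K2CO3, acetone) should alkylate the less hindered ring B phenol to give the mono-propargyl ether F14, with regioisomers removed by chromatography. The ring A phenol is then silylated again (TIPSOTf, 2,6-lutidine). The route is rejoined at 21.

## Further compounds

F1 | step 12 | cyclohexane-1,2,3,4-tetrol from 16, with the two arm-bearing ring carbons and both carbinols as in 16 and the ring hydroxyls as a mixture | COc1cc([C@H](O)[C@@H]2C(O)C(O)C(O)C(O)[C@H]2[C@@H](O)c2cc(OC)c(O[Si](C(C)C)(C(C)C)C(C)C)c(OC)c2)ccc1O[Si](C)(C)C(C)(C)C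
F2 | step 7 | S,S'-di(pyridin-2-yl) (1R,2R)-cyclohexa-3,5-diene-1,2-bis(carbothioate) | O=C(Sc1ccccn1)[C@@H]1C=CC=C[C@H]1C(=O)Sc1ccccn1
F3 | step 7 | [4-(tert-butyldimethylsilyloxy)-3-methoxyphenyl]magnesium bromide | COc1cc([Mg]Br)ccc1O[Si](C)(C)C(C)(C)C
F4 | step 7 | S-pyridin-2-yl (1R,6R)-6-[4-(tert-butyldimethylsilyloxy)-3-methoxybenzoyl]cyclohexa-2,4-diene-1-carbothioate | COc1cc(C(=O)[C@@H]2C=CC=C[C@H]2C(=O)Sc2ccccn2)ccc1O[Si](C)(C)C(C)(C)C
F5 | step 7 | [3,5-dimethoxy-4-(triisopropylsilyloxy)phenyl]magnesium bromide | COc1cc([Mg]Br)cc(OC)c1O[Si](C(C)C)(C(C)C)C(C)C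
F6 | step 11 | mixture of the C7/C7' carbinol epimers of 16 | COc1cc(C(O)[C@@H]2C=CC=C[C@H]2C(O)c2cc(OC)c(O[Si](C(C)C)(C(C)C)C(C)C)c(OC)c2)ccc1O[Si](C)(C)C(C)(C)C
F7 | step 2 | (±)-trans-S,S'-diphenyl cyclohexa-3,5-diene-1,2-bis(carbothioate), both enantiomers shown | O=C(Sc1ccccc1)[C@@H]1C=CC=C[C@H]1C(=O)Sc1ccccc1.O=C(Sc1ccccc1)[C@H]1C=CC=C[C@@H]1C(=O)Sc1ccccc1
F8 | step 16 | ethyl 2-{4-[(1R,3aS,4R,6aS)-4-[3,5-dimethoxy-4-(triisopropylsilyloxy)phenyl]tetrahydro-1H,3H-furo[3,4-c]furan-1-yl]-2-methoxyphenoxy}acetate | COc1cc([C@@H]2OC[C@@H]3[C@H]2CO[C@H]3c2cc(OC)c(O[Si](C(C)C)(C(C)C)C(C)C)c(OC)c2)ccc1OCC(=O)OCC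
F9 | step 16 | vanillin | COc1cc(C=O)ccc1O
F10 | step 16 | 3-methoxy-4-(triisopropylsilyloxy)benzaldehyde | COc1cc(C=O)ccc1O[Si](C(C)C)(C(C)C)C(C)C
F11 | step 16 | ethyl 3-hydroxy-3-[3-methoxy-4-(triisopropylsilyloxy)phenyl]-2-(aryloxy)propanoate, erythro-rich, both absolute senses at C7''/C8'' | COc1cc(C(O)C(C(=O)OCC)Oc2ccc([C@@H]3OC[C@@H]4[C@H]3CO[C@H]4c3cc(OC)c(O[Si](C(C)C)(C(C)C)C(C)C)c(OC)c3)cc2OC)ccc1O[Si](C(C)C)(C(C)C)C(C)C
F12 | step 16 | (1R,2S)-2-{4-[(1R,3aS,4R,6aS)-4-[3,5-dimethoxy-4-(triisopropylsilyloxy)phenyl]tetrahydro-1H,3H-furo[3,4-c]furan-1-yl]-2-methoxyphenoxy}-1-[3-methoxy-4-(triisopropylsilyloxy)phenyl]propane-1,3-diol | COc1cc([C@@H](O)[C@H](CO)Oc2ccc([C@@H]3OC[C@@H]4[C@H]3CO[C@H]4c3cc(OC)c(O[Si](C(C)C)(C(C)C)C(C)C)c(OC)c3)cc2OC)ccc1O[Si](C(C)C)(C(C)C)C(C)C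
F13 | step 14 | 4-[(1R,3aS,4R,6aS)-4-(4-hydroxy-3-methoxyphenyl)tetrahydro-1H,3H-furo[3,4-c]furan-1-yl]-2,6-dimethoxyphenol | COc1cc([C@@H]2OC[C@@H]3[C@H]2CO[C@H]3c2cc(OC)c(O)c(OC)c2)ccc1O
F14 | step 14 | 2,6-dimethoxy-4-[(1R,3aS,4R,6aS)-4-[3-methoxy-4-(prop-2-yn-1-yloxy)phenyl]tetrahydro-1H,3H-furo[3,4-c]furan-1-yl]phenol | COc1cc([C@@H]2OC[C@@H]3[C@H]2CO[C@H]3c2cc(OC)c(O)c(OC)c2)ccc1OCC#C
A1 | alternative 1 | trans-2,3-disubstituted 4-menthyloxybutanolide adduct (C7 carbinol as one epimer) | COc1cc([C@@H](O[Si]5(C(C)(C)C)C(C)(C)C)[C@H](CO5)Oc2ccc([C@H](O)[C@@H]3C(=O)O[C@H](O[C@H]4C[C@@H](C)CC[C@@H]4C(C)C)[C@H]3C3(SCCCS3)c3cc(OC)c(OCc4ccccc4)c(OC)c3)cc2OC)ccc1OCc1ccccc1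
A2 | alternative 1 | 2-(4-benzyloxy-3,5-dimethoxyphenyl)-1,3-dithiane | COc1cc(C2SCCCS2)cc(OC)c1OCc1ccccc1
A3 | alternative 1 | (5S)-5-[(1S,2R,5S)-menthyloxy]furan-2(5H)-one | O=C1O[C@H](O[C@H]2C[C@@H](C)CC[C@@H]2C(C)C)C=C1
A4 | alternative 1 | ring B aldehyde with the 7'',9''-di-tert-butylsilylene-protected glycerol ether and O-benzyl ring C | COc1cc([C@@H](O[Si]5(C(C)(C)C)C(C)(C)C)[C@H](CO5)Oc2ccc(C=O)cc2OC)ccc1OCc1ccccc1
A5 | alternative 2 | fully protected target (two benzyl ethers, 7'',9''-silylene) | COc1cc([C@@H](O[Si]5(C(C)(C)C)C(C)(C)C)[C@H](CO5)Oc2ccc([C@@H]3OC[C@@H]4[C@H]3CO[C@H]4c3cc(OC)c(OCc4ccccc4)c(OC)c3)cc2OC)ccc1OCc1ccccc1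
A6 | alternative 2 | (E)-cinnamyl ether of the ring B oxiranyl carbinol, C7 arranged in space as in the target, epoxide carbon undefined | COc1cc([C@@H](O[Si]5(C(C)(C)C)C(C)(C)C)[C@H](CO5)Oc2ccc([C@H](OC/C=C/c3cc(OC)c(OCc4ccccc4)c(OC)c3)C3CO3)cc2OC)ccc1OCc1ccccc1
A7 | alternative 3 | methyl vanillate 4-O-ether carrying the protected glycerol arm | COc1cc([C@@H](O[Si]5(C(C)(C)C)C(C)(C)C)[C@H](CO5)Oc2ccc(C(=O)OC)cc2OC)ccc1OCc1ccccc1
A8 | alternative 3 | ethynyl ether of the C8'' alcohol of the silylene-protected arylglycerol | COc1cc([C@@H](O[Si]5(C(C)(C)C)C(C)(C)C)[C@H](CO5)OC#C)ccc1OCc1ccccc1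
A9 | alternative 3 | methyl 3-methoxy-2-oxo-2H-pyran-5-carboxylate | COC(=O)C1=COC(=O)C(OC)=C1
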